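The route rests on an anionic oxy-Cope disconnection of ring B. With the decalin numbered C1 (allylic CHOAc), C2, C3/C8 (fusion), C4 (CHMe), C5 (CHOAc), C6, C7=C11 (C11 bears Me and C12H2O) and C9=C10(Me), the sequence O–C5–C6–C7(=C11)–C8–C9=C10 spanning the cis fusion maps onto the product of a [3,3] shift whose C6=C7=C11 carbons come from an allene. The precursor is a carvone-derived bicyclo[2.2.2]octene whose C5 carbinol carries an axially chiral allenyl group syn to the C8=C9 bridge. One operation breaks the sacrificial C5–C10 bond, forms C7–C8, closes ring B, creates C8 with the cis fusion and fixes the C7=C11 geometry.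

Key step: step 12

Remark: all intermediates are described with the decalin locants their atoms finally carry (in the bicycles C10 and C3 are the bridgeheads, C8=C9 is the etheno bridge, C1–C2 and C4–C5 are the saturated bridges); α is the face of the ring-fusion hydrogens H3 and H8; the copper hydride SN2′ reduction of step 11 is assumed to be anti, as is usual for copper-mediated openings of propargylic oxiranes.

Step 1
Reactants: 1 (R)-(−)-carvone
Product: 2 (R)-10-chlorocarvone
Conditions: Ca(OCl)2, CO2 (dry ice), CH2Cl2–H2O, 0 °C
Reagents that add atoms: calcium hypochlorite, [Ca+2].[O-]Cl.[O-]Cl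
Why: Ene-type allylic chlorination by hypochlorous acid attacks only the electron-rich 1,1-disubstituted alkene (the enone alkene is deactivated), transposes the double bond within the isopropenyl group and leaves the single stereocentre untouched.

Step 2
Reactants: 2 (R)-10-chlorocarvone
Product: 4 (1S,4S)-1-methyl-8-methylidenebicyclo[2.2.2]oct-5-en-2-one, via potassium dienolate 3 (not isolated)
Conditions: KOt-Bu, t-BuOH–THF, 0 → 23 °C
Reagents that add atoms: none
Why: Intramolecular enolate C-alkylation in which γ-deprotonation gives the extended dienolate, whose α-carbon (future C10) displaces the allylic chloride through a six-membered transition state; this makes the sacrificial C5–C10 bond, moves the ring alkene to C8=C9 and fixes the new quaternary bridgehead, because the tether from the existing stereocentre (future C3) can reach only one face.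

Step 3
Reactants: 4 bicyclic ketone
Product: 5 C1 alcohol (hydroxyl syn to the C4–C5 bridge)
Conditions: LiBH(s-Bu)3, THF, −78 °C; then NaOH, H2O2, 0 °C
Reagents that add atoms: none
Why: Diastereoselective ketone reduction by a bulky borohydride, which approaches C1 past the flat etheno bridge and not past the inward hydrogen of the C5 methylene, so the new C1 stereocentre carries its oxygen on the side of the C4–C5 bridge.

Step 4
Reactants: 5 C1 alcohol
Product: 7 C1 PMB ether, via sodium alkoxide 6 (not isolated)
Conditions: NaH, THF–DMF, 0 °C; then PMBCl, n-Bu4NI (cat.), 23 °C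
Reagents that add atoms: 4-methoxybenzyl chloride, COc1ccc(CCl)cc1
Why: Williamson ether synthesis on the secondary alkoxide installs a benzyl-type group that, unlike a silyl or acyl group, cannot move to the 1,3-syn C5 oxyanion formed in steps 10 and 12 and is removable oxidatively.

Step 5
Reactants: 7 C1 PMB ether
Product: 8 C5 allylic alcohol (both C5 epimers)
Conditions: SeO2 (0.5 equiv), t-BuOOH, CH2Cl2, 23 °C
Reagents that add atoms: selenium dioxide, O=[Se]=O; tert-butyl hydroperoxide, CC(C)(C)OO
Why: Riley allylic oxidation (ene reaction, then [2,3]-sigmatropic shift) can use only the C5 methylene, because the other allylic hydrogen sits at a bridgehead and the etheno bridge has none, so oxygen is placed at C5 with the C4 methylidene retained; the carbinol configuration does not matter because it is oxidised in step 6.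

Step 6
Reactants: 8 C5 allylic alcohol
Product: 9 C4-methylidene C5 ketone
Conditions: Dess–Martin periodinane, NaHCO3, CH2Cl2, 0 → 23 °C
Reagents that add atoms: none
Why: Dess–Martin oxidation converts both carbinol epimers into the same α-methylene ketone under buffered neutral conditions that spare the PMB ether and both alkenes.

Step 7
Reactants: 9 C4-methylidene C5 ketone
Product: 12 C5 ketone bearing the C4 methyl syn to the C8=C9 bridge, via lithium enolate 10 (not isolated), via C4 epimer 11 (not isolated)
Conditions: LiBH(s-Bu)3, THF, −78 °C; MeOH; then NaOMe (0.2 equiv), MeOH, 23 °C; recovered 11 re-equilibrated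
Reagents that add atoms: none
Why: Conjugate hydride reduction of the β-unsubstituted enone (its carbonyl carbon is screened by the quaternary bridgehead and the syn OPMB group), followed by base-mediated epimerisation through the only possible enolate, which should favour the C4 methyl on the etheno side where it escapes the inward C2–H that it meets in the kinetic epimer.

Step 8
Reactants: 13 (S)-2-methylglycidol
Product: 14 (R)-2-methyloxirane-2-carbaldehyde
Conditions: Dess–Martin periodinane, NaHCO3, CH2Cl2, 0 °C; filtered solution used at once
Reagents that add atoms: none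
Why: Dess–Martin oxidation of the primary alcohol under buffered non-aqueous conditions leaves the oxirane intact, and the quaternary stereocentre has no α-hydrogen to lose (the descriptor changes only through the priority rules).

Step 9
Reactants: 14 (R)-2-methyloxirane-2-carbaldehyde
Product: 15 (S)-2-ethynyl-2-methyloxirane
Conditions: dimethyl (1-diazo-2-oxopropyl)phosphonate, K2CO3, MeOH, 0 → 23 °C; pentane extraction, kept as a titrated THF solution
Reagents that add atoms: dimethyl (1-diazo-2-oxopropyl)phosphonate, CC(=O)C(=[N+]=[N-])P(=O)(OC)OC
Why: Ohira–Bestmann (Seyferth–Gilbert) homologation turns the aldehyde into the terminal alkyne under mild carbonate conditions that neither open the oxirane nor touch the quaternary centre.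

Step 10
Reactants: 12 C5 ketone; 15 (S)-2-ethynyl-2-methyloxirane
Product: 17 C5 propargylic carbinol bearing the alkynyl oxirane, via lithium acetylide 16 (not isolated)
Conditions: 15, n-BuLi, THF, −78 °C; anhydrous CeCl3, −78 °C; then 12, −78 → −40 °C; aq. NH4Cl
Reagents that add atoms: none
Why: 1,2-Addition of a cerium-modified lithium acetylide (weakly basic, so the C4 hydrogen is not removed), in which the OPMB group lying 1,3-syn over one face of the C5 carbonyl forces the slim nucleophile to enter from the etheno face; this sets C5 with the alkynyl group syn to C8=C9 and the hydroxyl anti to it.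

Step 11
Reactants: 17 C5 propargylic carbinol
Product: 19 allenyl diol, via silyl ether 18 (not isolated)
Conditions: CuCl (5 mol %), 1,3-bis(2,6-diisopropylphenyl)imidazolium chloride (5 mol %), NaOt-Bu (12 mol %), (EtO)2MeSiH, toluene, 0 °C; then K2CO3, MeOH, 23 °C
Reagents that add atoms: none
Why: Copper hydride catalysed SN2′ reduction of a propargylic oxirane, in which hydride is delivered to C6 anti to the breaking C11–O bond so that the C11 stereocentre becomes the allene axis (centre-to-axis chirality transfer) and the oxirane oxygen is kept as the C12 hydroxyl; the tertiary hydroxyl is no leaving group and the unactivated alkenes are inert.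

Step 12
Reactants: 19 allenyl diol
Product: 22 cis-decalone keto alcohol, via dipotassium dialkoxide 20 (not isolated), via dipotassium dienolate 21 (not isolated)
Conditions: KH (3.5 equiv), 18-crown-6 (2.5 equiv), THF, 0 → 23 °C; then −78 °C, AcOH in THF
Reagents that add atoms: none
Why: Deprotonation of both hydroxyls gives a crown-ether-separated dialkoxide in which the C5 oxyanion labilises the neighbouring C5–C10 σ bond, and a concerted anionic oxy-Cope ([3,3]-sigmatropic) shift along C7=C6–C5–C10–C9=C8 cleaves C5–C10, joins C7 to C8 and ends in the conjugated dienolate O–C5=C6–C7=C11, which the cold acetic acid quench protonates kinetically at C6 so that the C7=C11 alkene stays out of conjugation. The closest known reaction type is the anionic oxy-Cope rearrangement of 2-alkenylbicyclo[2.2.2]oct-5-en-2-ols to cis-fused octalones, together with the oxy-Cope shift of allenyl carbinols. Ring B (C3–C4–C5–C6–C7–C8) arises by a pericyclic, doubly suprafacial bond formation in a boat-shaped transition state enforced by the bicyclic skeleton, so exo/endo cyclisation labels do not apply, and the temporary third ring opens in the same event. The new stereocentre C8 and the cis fusion are controlled by the framework, since C7 can reach only the face of C8 turned toward the carbinol bridge, and the C7=C11 geometry is controlled by the allene axis, whose C11 methyl points at the etheno bridge in the reactive rotamer and therefore ends cis to C8 with C12 cis to C6. The step needs complete axis-to-alkene transfer and a dienolate that survives until the quench: the first is secured because the C5=C6 enolate must lie cis within ring B, so only one rotamer and one allene face can reach C8, and because step 10 placed the allenyl group syn to C8=C9; the second because C12 is kept as a potassium alkoxide, which cannot be expelled in a 1,6-elimination as a silyl ether at C12 could.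

Step 13
Reactants: 22 cis-decalone keto alcohol
Product: 23 C12 TBS ether of the decalone
Conditions: TBSCl, imidazole, CH2Cl2, 0 °C
Reagents that add atoms: tert-butyldimethylsilyl chloride, CC(C)(C)[Si](C)(C)Cl
Why: Silylation of the only hydroxyl group (primary and allylic; any cyclic hemiketal with the C5 ketone is drained through the open form) protects C12 while C5 and C1 are adjusted.

Step 14
Reactants: 23 C12 TBS ether of the decalone
Product: 24 C5 equatorial alcohol
Conditions: NaBH4, CeCl3·7H2O, MeOH, −78 °C
Reagents that add atoms: none
Why: Luche-type borohydride reduction under weakly acidic, non-enolising conditions (so the β,γ-alkene does not slip into conjugation), with axial hydride delivery from the convex face of the cis-decalone, away from ring A folded over the other face; this sets C5 with an equatorial hydroxyl trans to the equatorial C4 methyl.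

Step 15
Reactants: 24 C5 equatorial alcohol
Product: 25 C1,C5-diol
Conditions: DDQ, CH2Cl2–pH 7 phosphate buffer, 0 °C
Reagents that add atoms: none
Why: Oxidative PMB ether cleavage (hydride abstraction from the electron-rich benzylic carbon by DDQ, then hydrolysis of the oxocarbenium ion) frees the C1 hydroxyl under buffered conditions that leave the silyl ether and the alkenes alone.

Step 16
Reactants: 25 C1,C5-diol
Product: 26 C1,C5-diacetate C12 silyl ether
Conditions: Ac2O, pyridine, DMAP (cat.), CH2Cl2, 23 °C
Reagents that add atoms: acetic anhydride, CC(=O)OC(C)=O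
Why: DMAP-catalysed acetylation esterifies both secondary alcohols at oxygen, so C1 and C5 keep their configuration.

Step 17
Reactants: 26 C1,C5-diacetate C12 silyl ether
Product: 27 diacetate primary allylic alcohol
Conditions: HF·pyridine, pyridine, THF, 0 → 23 °C
Reagents that add atoms: none
Why: Fluoride-mediated desilylation under buffered, non-basic conditions removes the primary TBS ether without acetate migration or hydrolysis.

Step 18
Reactants: 27 diacetate primary allylic alcohol
Product: 28 CNP0262962.1 (target)
Conditions: acetic formic anhydride, pyridine, CH2Cl2, −20 → 0 °C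
Reagents that add atoms: acetic formic anhydride, CC(=O)OC=O
Why: O-Formylation with the mixed anhydride, whose formyl carbonyl is the more electrophilic one, converts the primary allylic alcohol into the formate without disturbing the acetates.

Compound list
1 | (R)-(−)-carvone | CC1=CC[C@H](CC1=O)C(=C)C | starting material
2 | (R)-10-chlorocarvone, (R)-5-(3-chloroprop-1-en-2-yl)-2-methylcyclohex-2-en-1-one | CC1=CC[C@H](CC1=O)C(=C)CCl | intermediate
3 | potassium dienolate of 2 (O–C1=C10–C9=C8) | [K+].[O-]C1=C(C)C=C[C@H](C1)C(=C)CCl | intermediate
4 | (1S,4S)-1-methyl-8-methylidenebicyclo[2.2.2]oct-5-en-2-one (C1 ketone, C10 methyl bridgehead, C3 bridgehead H, C8=C9 etheno bridge, C5H2–C4(=CH2) bridge) | C[C@]12C=C[C@H](CC1=O)C(=C)C2 | intermediate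
5 | C1 alcohol of 4, hydroxyl syn to the C4–C5 bridge and anti to C8=C9 | C[C@]12C=C[C@H](C[C@H]1O)C(=C)C2 | intermediate
6 | sodium alkoxide of 5 | [Na+].C[C@]12C=C[C@H](C[C@H]1[O-])C(=C)C2 | intermediate
7 | 4-methoxybenzyl ether of 5 | C[C@]12C=C[C@H](C[C@H]1OCc3ccc(OC)cc3)C(=C)C2 | intermediate
8 | C5 allylic alcohol of 7 (C5 epimers, C4 methylidene retained) | C[C@]12C=C[C@H](C[C@H]1OCc3ccc(OC)cc3)C(=C)C2O | intermediate
9 | exocyclic enone: C5 ketone, C4 methylidene, C1 OPMB syn to the carbonyl bridge | C[C@]12C=C[C@H](C[C@H]1OCc3ccc(OC)cc3)C(=C)C2=O | intermediate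
10 | lithium enolate O–C5=C4(Me) from 9 | [Li+].C[C@]12C=C[C@H](C[C@H]1OCc3ccc(OC)cc3)C(C)=C2[O-] | intermediate
11 | C4 epimer of 12 (C4 methyl anti to the C8=C9 bridge) | C[C@]12C=C[C@H](C[C@H]1OCc3ccc(OC)cc3)[C@H](C)C2=O | intermediate
12 | 7-(4-methoxybenzyloxy)-1,3-dimethylbicyclo[2.2.2]oct-5-en-2-one: C5 ketone, C4 methyl syn to the C8=C9 bridge, C1 OPMB syn to the carbonyl bridge | C[C@]12C=C[C@H](C[C@H]1OCc3ccc(OC)cc3)[C@@H](C)C2=O | intermediate
13 | (S)-2-methylglycidol | OC[C@@]1(C)CO1 | starting material
14 | (R)-2-methyloxirane-2-carbaldehyde | O=C[C@@]1(C)CO1 | intermediate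
15 | (S)-2-ethynyl-2-methyloxirane | C#C[C@@]1(C)CO1 | intermediate
16 | lithium acetylide of 15 | [Li+].[C-]#C[C@@]1(C)CO1 | intermediate
17 | C5 tertiary propargylic carbinol: alkynyl syn to C8=C9, hydroxyl anti, (S)-oxirane at C11 | C[C@]12C=C[C@H](C[C@H]1OCc3ccc(OC)cc3)[C@@H](C)[C@@]2(O)C#C[C@@]4(C)CO4 | intermediate
18 | O12 diethoxy(methyl)silyl ether of 19 | C[C@]12C=C[C@H](C[C@H]1OCc3ccc(OC)cc3)[C@@H](C)[C@@]2(O)C([H])=[C@]=C(C)CO[Si](C)(OCC)OCC | intermediate
19 | allenyl diol: C5 carbinol bearing C6H=C7=C11(Me)CH2OH, axis M (seen from C6 with C5 at twelve o'clock, the C11 methyl is at three o'clock) | C[C@]12C=C[C@H](C[C@H]1OCc3ccc(OC)cc3)[C@@H](C)[C@@]2(O)C([H])=[C@]=C(C)CO | intermediate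
20 | dipotassium dialkoxide of 19 | [K+].[K+].C[C@]12C=C[C@H](C[C@H]1OCc3ccc(OC)cc3)[C@@H](C)[C@@]2([O-])C([H])=[C@]=C(C)C[O-] | intermediate
21 | dipotassium salt of the rearranged dienolate (O–C5=C6–C7=C11) with C12 alkoxide | [K+].[K+].COc1ccc(CO[C@@H]2C[C@@H]3[C@@H](C)C([O-])=C/C(=C(/C)C[O-])[C@@H]3C=C2C)cc1 | intermediate
22 | cis-decalone: H3 and H8 α, 1β-OPMB, 4α-methyl, 5-oxo, C9=C10(Me), (E)-C7=C11 (methyl cis to C8) with free C12 hydroxyl | COc1ccc(CO[C@@H]2C[C@@H]3[C@@H](C)C(=O)C/C(=C(/C)CO)[C@@H]3C=C2C)cc1 | intermediate
23 | C12 tert-butyldimethylsilyl ether of 22 | COc1ccc(CO[C@@H]2C[C@@H]3[C@@H](C)C(=O)C/C(=C(/C)CO[Si](C)(C)C(C)(C)C)[C@@H]3C=C2C)cc1 | intermediate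
24 | 5β (equatorial) alcohol from 23 | COc1ccc(CO[C@@H]2C[C@@H]3[C@@H](C)[C@H](O)C/C(=C(/C)CO[Si](C)(C)C(C)(C)C)[C@@H]3C=C2C)cc1 | intermediate
25 | 1β,5β-diol, C12 silyl ether | O[C@@H]1C[C@@H]2[C@@H](C)[C@H](O)C/C(=C(/C)CO[Si](C)(C)C(C)(C)C)[C@@H]2C=C1C | intermediate
26 | 1β,5β-diacetate, C12 silyl ether | CC(=O)O[C@@H]1C[C@@H]2[C@@H](C)[C@H](OC(C)=O)C/C(=C(/C)CO[Si](C)(C)C(C)(C)C)[C@@H]2C=C1C | intermediate
27 | 1β,5β-diacetate with free C12 hydroxyl | CC(=O)O[C@@H]1C[C@@H]2[C@@H](C)[C@H](OC(C)=O)C/C(=C(/C)CO)[C@@H]2C=C1C | intermediate
28 | CNP0262962.1: cis-decalin 1β,5β-diacetate, 4α-methyl, (E)-C7=C11 alkylidene, C12 formate | CC(=O)O[C@@H]1C[C@@H]2[C@@H](C)[C@H](OC(C)=O)C/C(=C(/C)COC=O)[C@@H]2C=C1C | target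

Total step count: 18. Longest linear sequence: 16 (steps 1–7 and 10–18; steps 8–9 make the side fragment).

Steps most likely to fail

Step 12. The free dienolate may lose the C7=C11 geometry by rotation at its terminus, may be protonated at C11 instead of C6, or an alkoxide may add to the allene before the shift. The fallback runs the rearrangement without any charge. Setting out from diol 19, TBSCl and imidazole give the C12 silyl ether F1, and TMSOTf with 2,6-lutidine gives the tertiary trimethylsilyl ether F2. Heating F2 in degassed o-dichlorobenzene (sealed tube, about 180 °C) should bring about the thermal siloxy-Cope shift to the trimethylsilyl dienol ether F3. MeLi in THF at −78 °C then unmasks the lithium dienolate F4, which at that temperature should not expel the silyloxide and is protonated at C6 with acetic acid. This gives ketone 23, where the route continues with step 14.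

Step 11. Hydride may be delivered on the same side as the departing oxygen, which would invert the allene axis and hence the alkene geometry after step 12. The fallback inverts C11 instead of changing the reduction. (R)-2-Methylglycidol F5 is oxidised with Dess–Martin periodinane to (S)-2-methyloxirane-2-carbaldehyde F6 and homologated with the Ohira–Bestmann reagent to (R)-2-ethynyl-2-methyloxirane F7. Its lithium acetylide F8 adds to ketone 12 to give the C11-epimeric carbinol F9. A syn reduction of F9 under the conditions of step 11 then converges on silyl ether 18 and diol 19, where the route is rejoined.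

Step 9. The low-boiling alkyne may be lost on isolation or its oxirane opened by methoxide, which would also leave the acetylide stoichiometry of step 10 uncertain. The fallback never isolates the terminal alkyne. Setting out from aldehyde 14, Corey–Fuchs olefination (CBr4, PPh3, Et3N, CH2Cl2, 0 °C) gives the non-volatile (S)-2-(2,2-dibromoethenyl)-2-methyloxirane F10. Two equivalents of n-BuLi in THF at −78 °C convert F10 directly into lithium acetylide 16, which is combined with CeCl3 and ketone 12 as in step 10 to return to the route at carbinol 17.

Further compounds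
F1 | step 12 | C12 tert-butyldimethylsilyl ether of allenyl diol 19 | C[C@]12C=C[C@H](C[C@H]1OCc3ccc(OC)cc3)[C@@H](C)[C@@]2(O)C([H])=[C@]=C(C)CO[Si](C)(C)C(C)(C)C
F2 | step 12 | C5 trimethylsilyl ether of F1 | C[C@]12C=C[C@H](C[C@H]1OCc3ccc(OC)cc3)[C@@H](C)[C@@]2(O[Si](C)(C)C)C([H])=[C@]=C(C)CO[Si](C)(C)C(C)(C)C
F3 | step 12 | trimethylsilyl dienol ether (C5=C6, C7=C11) of the cis-decalin, C12 silyl ether | COc1ccc(CO[C@@H]2C[C@@H]3[C@@H](C)C(O[Si](C)(C)C)=C/C(=C(/C)CO[Si](C)(C)C(C)(C)C)[C@@H]3C=C2C)cc1
F4 | step 12 | lithium dienolate from F3 | [Li+].COc1ccc(CO[C@@H]2C[C@@H]3[C@@H](C)C([O-])=C/C(=C(/C)CO[Si](C)(C)C(C)(C)C)[C@@H]3C=C2C)cc1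
F5 | step 11 | (R)-2-methylglycidol | OC[C@]1(C)CO1
F6 | step 11 | (S)-2-methyloxirane-2-carbaldehyde | O=C[C@]1(C)CO1
F7 | step 11 | (R)-2-ethynyl-2-methyloxirane | C#C[C@]1(C)CO1
F8 | step 11 | lithium acetylide of F7 | [Li+].[C-]#C[C@]1(C)CO1
F9 | step 11 | C11 epimer of carbinol 17 ((R)-oxirane) | C[C@]12C=C[C@H](C[C@H]1OCc3ccc(OC)cc3)[C@@H](C)[C@@]2(O)C#C[C@]4(C)CO4
F10 | step 9 | (S)-2-(2,2-dibromoethenyl)-2-methyloxirane | BrC(Br)=C[C@@]1(C)CO1
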